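The C4‑methyl cyclopentene (C1–C5) fused to the seven‑membered ring (C1, C5–C10) that carries the C10 methyl is read as the imprint of a decalin photorearrangement. Irradiating a cross‑conjugated eudesma‑1,4‑dien‑3‑one in aqueous acetic acid joins C1 to C5, cuts C5–C10 and hydrates C10. Ring A thereby contracts to a cyclopentenone and ring B expands to the cycloheptane in one operation, with C7 and C8 untouched. The precursor is a carvone‑derived 7‑isopropyl‑8‑silyloxy dienone whose ring B already holds the trans C7/C8 pair. C1=C10, H5 and the 3‑ene are adjusted afterwards, and the vanillate is attached last.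

Key step: step 8

Remarks on the chemistry
- The target is read as (5R,7R,8S)‑guaia‑1(10),3‑dien‑8‑yl vanillate: C7 isopropyl and C8 oxygen trans, H5 on the same face as the isopropyl group.
- Bicyclic compounds carry eudesmane or guaiane numbering; monocyclic ones carry carvone numbering (C1 = carbonyl carbon).
- Compounds 8–13 are drawn as the expected major C10 epimer. The other epimer would take the same steps and converge at 14, where C1 and C10 become trigonal.

Step 1
Reactants: 1 (R)-carvone
Product: 2 (R)-carvotanacetone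
Conditions: H2 (1 atm), RhCl(PPh3)3 (cat.), benzene, rt
Reagents that add atoms: none
Why: Chemoselective homogeneous hydrogenation with RhCl(PPh3)3 saturates the unhindered 1,1‑disubstituted isopropenyl alkene and spares the trisubstituted enone alkene, removing the group that would let the later dienol ether aromatise to a carvacrol derivative; C5 is untouched.

Step 2
Reactants: 2 (R)-carvotanacetone
Product: 3 linear dienol silyl ether, tert‑butyldimethyl{[(5R)-2-methyl-5-(propan-2-yl)cyclohexa-1,3-dien-1-yl]oxy}silane
Conditions: TBSOTf, Et3N, CH2Cl2, 0 °C to rt (equilibrating)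
Reagents that add atoms: tert‑butyldimethylsilyl triflate, CC(C)(C)[Si](C)(C)OS(=O)(=O)C(F)(F)F
Why: Soft enolisation (silyl triflate and amine) under equilibrating conditions should give the through‑conjugated 1‑silyloxy‑1,3‑diene by loss of a C4 proton, the thermodynamic silyl dienol ether of a 2‑alkylcyclohexenone, with C5 unaffected.

Step 3
Reactants: 3 linear dienol silyl ether
Product: 4 (4R,5R)-4-hydroxy-2-methyl-5-(propan-2-yl)cyclohex-2-en-1-one
Conditions: mCPBA, NaHCO3, CH2Cl2, −20 to 0 °C; aq. Na2S2O3/NaHCO3 work‑up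
Reagents that add atoms: mCPBA, OOC(=O)c1cccc(Cl)c1
Why: Vinylogous Rubottom oxidation: the peracid epoxidises the electron‑rich diene at its C3=C4 end from the face opposite the neighbouring C5 isopropyl group, and collapse of the epoxide with loss of the silyl group regenerates the enone, so the C4 hydroxyl is set trans to isopropyl by substrate control.

Step 4
Reactants: 4 (4R,5R)-4-hydroxy-2-methyl-5-(propan-2-yl)cyclohex-2-en-1-one
Product: 5 (4R,5R)-2-methyl-5-(propan-2-yl)-4-(triisopropylsilyloxy)cyclohex-2-en-1-one
Conditions: TIPSOTf, 2,6‑lutidine, CH2Cl2, −78 to 0 °C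
Reagents that add atoms: triisopropylsilyl triflate, CC(C)[Si](OS(=O)(=O)C(F)(F)F)(C(C)C)C(C)C
Why: Silylation of a hindered secondary alcohol with a silyl triflate and a hindered pyridine base; the triisopropylsilyl ether is chosen because it should survive the alkoxide of step 6 and the aqueous acetic acid of step 8 and has no chromophore.

Step 5
Reactants: 5 (4R,5R)-2-methyl-5-(propan-2-yl)-4-(triisopropylsilyloxy)cyclohex-2-en-1-one
Product: 6 (4S,5R)-2-methyl-5-(propan-2-yl)-4-(triisopropylsilyloxy)cyclohexan-1-one (C2 epimers)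
Conditions: H2 (1 atm), 10% Pd/C, EtOAc, rt
Reagents that add atoms: none
Why: Heterogeneous hydrogenation of the conjugated alkene over Pd/C in a non‑protic solvent should leave the silyl ether intact; the C2 configuration is irrelevant because C2 is enolised in step 6.

Step 6
Reactants: 6 (4S,5R)-2-methyl-5-(propan-2-yl)-4-(triisopropylsilyloxy)cyclohexan-1-one; 7 ethyl vinyl ketone
Product: 10 (7R,8S,10S)-8-(triisopropylsilyloxy)eudesm-4-en-3-one, via Michael diketone 8 (not isolated), via aldol ketol 9 (not isolated)
Conditions: 7 (1.5 equiv), KOH (0.2 equiv), EtOH, 0 °C to rt; then NaOMe (0.5 equiv), MeOH, 60 °C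
Reagents that add atoms: none
Why: Robinson annulation: under protic equilibrating base the more substituted C2 enolate adds to the enone (Michael) and the 1,5‑diketone closes by aldol condensation; axial attack on the chair enolate with equatorial C4/C5 substituents should place the angular methyl mainly trans to isopropyl, a centre (C10) that is erased in step 9.

Step 7
Reactants: 10 (7R,8S,10S)-8-(triisopropylsilyloxy)eudesm-4-en-3-one
Product: 11 (7R,8S,10R)-8-(triisopropylsilyloxy)eudesma-1,4-dien-3-one
Conditions: DDQ, dioxane, reflux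
Reagents that add atoms: none
Why: Quinone dehydrogenation of a 4‑en‑3‑one under neutral conditions proceeds through the kinetic 2,4‑dienol with hydride abstraction from C1 and gives the cross‑conjugated 1,4‑dien‑3‑one; quaternary C10 rules out aromatisation and the silyl ether is inert.

Step 8
Reactants: 11 (7R,8S,10R)-8-(triisopropylsilyloxy)eudesma-1,4-dien-3-one
Product: 13 (1S,7R,8S,10S)-10-hydroxy-8-(triisopropylsilyloxy)guai-4-en-3-one, via oxyallyl zwitterion 12 (not isolated)
Conditions: hν (Pyrex‑filtered medium‑pressure mercury lamp, >290 nm), AcOH/H2O 1:1, N2, 15–20 °C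
Reagents that add atoms: water, O
Why: Excitation (n→π*) of the cross‑conjugated dienone and intersystem crossing lead to bonding between the two β‑carbons C1 and C5, and electron demotion gives the bicyclo[3.1.0] oxyallyl zwitterion 12; in the acidic medium it is O‑protonated and its C5–C10 cyclopropane bond cleaves as water adds to C10, leaving the 4‑en‑3‑one. The closest known reaction type is the cross‑conjugated cyclohexadienone photorearrangement run in aqueous acid (santonin to isophotosantonic lactone), in which the zwitterion of the type A pathway is trapped solvolytically. The cyclopentenone ring (C1–C5) closes by photochemical 1,5‑bonding across ring A (formally a 3‑exo closure onto C5 that creates the C1–C5–C10 cyclopropane), and the seven‑membered ring (C1, C5–C10) arises by ring expansion when the shared C5–C10 bond is cut, not by a cyclisation. Both new stereocentres follow stereospecifically from the existing C10 centre: C1 bonds to C5 on the face of ring B opposite the C10 methyl and water enters C10 anti to the departing C5, so H1 and the C10 hydroxyl end up cis; both centres are flattened in step 9. The step needs cleavage of C5–C10 in preference to C1–C10 (which would give a spiro ketone) and solvolytic opening in preference to the 1,4‑shift to the lumiketone: the C4 methyl stabilises positive charge at C4 and so directs cleavage of the bond to C5, and the protic acidic solvent intercepts the zwitterion. C7 and C8 take no part.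

Step 9
Reactants: 13 (1S,7R,8S,10S)-10-hydroxy-8-(triisopropylsilyloxy)guai-4-en-3-one
Product: 14 (7R,8S)-8-(triisopropylsilyloxy)guaia-1(10),4-dien-3-one
Conditions: Burgess reagent (methyl N‑(triethylammoniosulfonyl)carbamate), toluene, 50 °C
Reagents that add atoms: none
Why: Burgess dehydration (syn elimination through the sulfamate ester): H1 is cis to the C10 hydroxyl and is the most acidic β‑hydrogen (γ to the enone), so elimination should give the conjugated C1=C10 alkene under neutral conditions that do not threaten the C8 silyloxy group, which in the product is vinylogously β to the ketone.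

Step 10
Reactants: 14 (7R,8S)-8-(triisopropylsilyloxy)guaia-1(10),4-dien-3-one
Product: 15 (3R,7R,8S)-8-(triisopropylsilyloxy)guaia-1(10),4-dien-3-ol
Conditions: (S)-2-methyl-CBS-oxazaborolidine (0.2 equiv), BH3·SMe2, THF, −30 °C; MeOH quench
Reagents that add atoms: none
Why: Corey–Bakshi–Shibata reduction: with the methyl‑substituted alkenyl arm (C4) as the large group and the C2 methylene as the small one, the (S)-oxazaborolidine should give the (3R)-carbinol 1,2‑selectively by reagent control, placing the hydroxyl on the face of the flat bicycle opposite the C7 isopropyl group.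

Step 11
Reactants: 15 (3R,7R,8S)-8-(triisopropylsilyloxy)guaia-1(10),4-dien-3-ol
Product: 19 (5R,7R,8S)-8-(triisopropylsilyloxy)guaia-1(10),3-diene, via hydrazone adduct 16 (not isolated), via sulfonylhydrazine 17 (not isolated), via allylic diazene 18 (not isolated)
Conditions: IPNBSH (N'-isopropylidene-2-nitrobenzenesulfonohydrazide), PPh3, DEAD, THF, 0 °C to rt; then CF3CH2OH/H2O 1:1, rt
Reagents that add atoms: none
Why: Reductive allylic transposition through an allylic diazene: Mitsunobu displacement by the sulfonyl hydrazone nitrogen inverts C3, hydrolysis and loss of sulfinic acid unmask the monoalkyl diazene, and its retro‑ene loss of N2 transfers hydrogen suprafacially to C5 on the face bearing nitrogen while the alkene moves to C3=C4, so H5 is set cis to the C7 isopropyl group by the C3 centre.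

Step 12
Reactants: 19 (5R,7R,8S)-8-(triisopropylsilyloxy)guaia-1(10),3-diene
Product: 20 (5R,7R,8S)-guaia-1(10),3-dien-8-ol
Conditions: TBAF, THF, rt to 40 °C
Reagents that add atoms: none
Why: Fluoride‑mediated desilylation under non‑acidic conditions, which the skipped 1(10),3‑diene and its doubly allylic H5 should tolerate.

Step 13
Reactants: 21 vanillic acid
Product: 22 4-acetoxy-3-methoxybenzoic acid
Conditions: Ac2O, pyridine, rt; aqueous work‑up
Reagents that add atoms: acetic anhydride, CC(=O)OC(C)=O
Why: O‑Acetylation masks the phenol so that the acid can be activated in step 14 without self‑condensation; any mixed anhydride at the carboxyl group hydrolyses on work‑up.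

Step 14
Reactants: 20 (5R,7R,8S)-guaia-1(10),3-dien-8-ol; 22 4-acetoxy-3-methoxybenzoic acid
Product: 23 (5R,7R,8S)-guaia-1(10),3-dien-8-yl 4-acetoxy-3-methoxybenzoate
Conditions: EDC·HCl, DMAP, CH2Cl2, rt
Reagents that add atoms: none
Why: Steglich esterification (carbodiimide activation with DMAP acyl transfer) acylates the secondary C8 alcohol with retention, since no bond to C8 is broken.

Step 15
Reactants: 23 (5R,7R,8S)-guaia-1(10),3-dien-8-yl 4-acetoxy-3-methoxybenzoate
Product: 24 (5R,7R,8S)-guaia-1(10),3-dien-8-yl 4-hydroxy-3-methoxybenzoate (target)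
Conditions: K2CO3 (0.2 equiv), MeOH, 0 °C
Reagents that add atoms: none
Why: Base‑catalysed methanolysis (transesterification) should cleave the activated aryl acetate far faster than the hindered secondary benzoate, whose carbonyl is further deactivated once the para‑phenoxide is freed.

Compound list
1 | (R)-carvone, (5R)-2-methyl-5-(prop-1-en-2-yl)cyclohex-2-en-1-one | CC1=CC[C@H](CC1=O)C(C)=C | starting material
2 | (R)-carvotanacetone, (5R)-2-methyl-5-(propan-2-yl)cyclohex-2-en-1-one | CC1=CC[C@H](CC1=O)C(C)C | intermediate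
3 | tert-butyldimethyl{[(5R)-2-methyl-5-(propan-2-yl)cyclohexa-1,3-dien-1-yl]oxy}silane (linear dienol silyl ether) | CC1=C(O[Si](C)(C)C(C)(C)C)C[C@@H](C=C1)C(C)C | intermediate
4 | (4R,5R)-4-hydroxy-2-methyl-5-(propan-2-yl)cyclohex-2-en-1-one (OH trans to isopropyl) | CC1=C[C@H](O)[C@H](CC1=O)C(C)C | intermediate
5 | (4R,5R)-2-methyl-5-(propan-2-yl)-4-(triisopropylsilyloxy)cyclohex-2-en-1-one | CC1=C[C@H](O[Si](C(C)C)(C(C)C)C(C)C)[C@H](CC1=O)C(C)C | intermediate
6 | (4S,5R)-2-methyl-5-(propan-2-yl)-4-(triisopropylsilyloxy)cyclohexan-1-one (C2 epimers) | CC1C[C@H](O[Si](C(C)C)(C(C)C)C(C)C)[C@H](CC1=O)C(C)C | intermediate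
7 | ethyl vinyl ketone (pent-1-en-3-one) | CCC(=O)C=C | starting material
8 | (2S,4S,5R)-2-methyl-2-(3-oxopentyl)-5-(propan-2-yl)-4-(triisopropylsilyloxy)cyclohexan-1-one (Michael diketone, not isolated) | CCC(=O)CC[C@@]1(C)C[C@H](O[Si](C(C)C)(C(C)C)C(C)C)[C@H](CC1=O)C(C)C | intermediate
9 | (7R,8S,10S)-5-hydroxy-8-(triisopropylsilyloxy)eudesman-3-one (aldol ketol, C4 and C5 unassigned, not isolated) | O=C1CC[C@@]2(C)C[C@H](O[Si](C(C)C)(C(C)C)C(C)C)[C@@H](C(C)C)CC2(O)C1C | intermediate
10 | (7R,8S,10S)-8-(triisopropylsilyloxy)eudesm-4-en-3-one (C10 methyl trans to C7 isopropyl) | O=C1CC[C@@]2(C)C[C@H](O[Si](C(C)C)(C(C)C)C(C)C)[C@@H](C(C)C)CC2=C1C | intermediate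
11 | (7R,8S,10R)-8-(triisopropylsilyloxy)eudesma-1,4-dien-3-one | O=C1C=C[C@@]2(C)C[C@H](O[Si](C(C)C)(C(C)C)C(C)C)[C@@H](C(C)C)CC2=C1C | intermediate
12 | bicyclo[3.1.0] oxyallyl zwitterion (C1–C5–C10 cyclopropane, C3 oxide, C2–C4 allyl cation; not isolated) | [O-]C1=C[C@@H]2[C@@]3(C)C[C@H](O[Si](C(C)C)(C(C)C)C(C)C)[C@@H](C(C)C)C[C@@]23[C+]1C | intermediate
13 | (1S,7R,8S,10S)-10-hydroxy-8-(triisopropylsilyloxy)guai-4-en-3-one (H1 cis to 10-OH) | O=C1C[C@H]2C(=C1C)C[C@H](C(C)C)[C@@H](O[Si](C(C)C)(C(C)C)C(C)C)C[C@]2(C)O | intermediate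
14 | (7R,8S)-8-(triisopropylsilyloxy)guaia-1(10),4-dien-3-one | O=C1CC2=C(C)C[C@H](O[Si](C(C)C)(C(C)C)C(C)C)[C@@H](C(C)C)CC2=C1C | intermediate
15 | (3R,7R,8S)-8-(triisopropylsilyloxy)guaia-1(10),4-dien-3-ol | O[C@@H]1CC2=C(C)C[C@H](O[Si](C(C)C)(C(C)C)C(C)C)[C@@H](C(C)C)CC2=C1C | intermediate
16 | 2-nitro-N'-(propan-2-ylidene)-N-[(3S,7R,8S)-8-(triisopropylsilyloxy)guaia-1(10),4-dien-3-yl]benzenesulfonohydrazide (not isolated) | CC(C)=NN([C@H]1CC2=C(C)C[C@H](O[Si](C(C)C)(C(C)C)C(C)C)[C@@H](C(C)C)CC2=C1C)S(=O)(=O)c1ccccc1[N+](=O)[O-] | intermediate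
17 | 2-nitro-N-[(3S,7R,8S)-8-(triisopropylsilyloxy)guaia-1(10),4-dien-3-yl]benzenesulfonohydrazide (not isolated) | NN([C@H]1CC2=C(C)C[C@H](O[Si](C(C)C)(C(C)C)C(C)C)[C@@H](C(C)C)CC2=C1C)S(=O)(=O)c1ccccc1[N+](=O)[O-] | intermediate
18 | (3S,7R,8S)-3-diazenyl-8-(triisopropylsilyloxy)guaia-1(10),4-diene (not isolated) | N=N[C@H]1CC2=C(C)C[C@H](O[Si](C(C)C)(C(C)C)C(C)C)[C@@H](C(C)C)CC2=C1C | intermediate
19 | (5R,7R,8S)-8-(triisopropylsilyloxy)guaia-1(10),3-diene | CC(C)[Si](C(C)C)(C(C)C)O[C@H]1CC(C)=C2CC=C(C)[C@H]2C[C@@H]1C(C)C | intermediate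
20 | (5R,7R,8S)-guaia-1(10),3-dien-8-ol | O[C@H]1CC(C)=C2CC=C(C)[C@H]2C[C@@H]1C(C)C | intermediate
21 | vanillic acid | COc1cc(C(=O)O)ccc1O | starting material
22 | 4-acetoxy-3-methoxybenzoic acid | COc1cc(C(=O)O)ccc1OC(C)=O | intermediate
23 | (5R,7R,8S)-guaia-1(10),3-dien-8-yl 4-acetoxy-3-methoxybenzoate | COc1cc(C(=O)O[C@H]2CC(C)=C3CC=C(C)[C@H]3C[C@@H]2C(C)C)ccc1OC(C)=O | intermediate
24 | (5R,7R,8S)-guaia-1(10),3-dien-8-yl 4-hydroxy-3-methoxybenzoate, CNP0156298.2 | COc1cc(C(=O)O[C@H]2CC(C)=C3CC=C(C)[C@H]3C[C@@H]2C(C)C)ccc1O | target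

Total step count: 15.
Longest linear sequence: 14 steps (steps 1–12, 14 and 15; step 13 prepares the acid component).

Steps most likely to fail

1. Step 8. Capture of the ring‑opened cation by water may lose out to sigmatropic collapse of the zwitterion to the lumiketone, the product enone may undergo secondary photolysis, and the silyl ether may hydrolyse slowly in the aqueous acid. The fallback sets out from 11 and irradiates it in anhydrous acetic acid, so that acetate traps C10 and gives (1S,7R,8S,10S)-3-oxo-8-(triisopropylsilyloxy)guai-4-en-10-yl acetate F1. Treatment of F1 with DBU in toluene (rt to 50 °C) removes H1, which is γ to the ketone, and expels acetate in a vinylogous E1cB elimination. This returns to the route at 14 and bypasses 13 and step 9.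

2. Step 11. Mitsunobu activation of the doubly allylic C3 alcohol may cause ionisation instead of clean SN2 displacement, with loss of stereochemical fidelity at C3 or elimination to a fulvene. The fallback sets out from 15 and converts it with ClCO2Me and pyridine (CH2Cl2, 0 °C) into methyl (3R,7R,8S)-8-(triisopropylsilyloxy)guaia-1(10),4-dien-3-yl carbonate F2. Formate hydrogenolysis of F2 (Pd(OAc)2, PBu3, HCO2NH4, THF, rt) generates zerovalent palladium, which ionises the carbonate with inversion. Hydride is then delivered from the metal to the more substituted allyl terminus C5, again on the face opposite the original C3 oxygen. This comes back to the route at 19.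

3. Step 2. Enolisation may go toward C6 and give the cross‑conjugated 2‑silyloxy diene, so that the peracid of step 3 would oxidise the wrong carbon. The fallback sets out from 2. Deconjugation (t‑BuOK, t‑BuOH, rt, then quench into cold aqueous AcOH; kinetic α‑protonation of the extended dienolate) gives (5R)-2-methyl-5-(propan-2-yl)cyclohex-3-en-1-one F3. Epoxidation of its isolated C3=C4 alkene (mCPBA, NaHCO3, CH2Cl2, 0 °C) anti to the isopropyl group gives (3S,4R,5R)-3,4-epoxy-2-methyl-5-(propan-2-yl)cyclohexan-1-one F4. Et3N in CH2Cl2 then opens the β,γ‑epoxy ketone by E1cB elimination, which returns to the route at 4 with the oxygen regiospecifically on C4.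

Further compounds
F1 | step 8 | (1S,7R,8S,10S)-3-oxo-8-(triisopropylsilyloxy)guai-4-en-10-yl acetate | O=C1C[C@H]2C(=C1C)C[C@H](C(C)C)[C@@H](O[Si](C(C)C)(C(C)C)C(C)C)C[C@]2(C)OC(C)=O
F2 | step 11 | methyl (3R,7R,8S)-8-(triisopropylsilyloxy)guaia-1(10),4-dien-3-yl carbonate | COC(=O)O[C@@H]1CC2=C(C)C[C@H](O[Si](C(C)C)(C(C)C)C(C)C)[C@@H](C(C)C)CC2=C1C
F3 | step 2 | (5R)-2-methyl-5-(propan-2-yl)cyclohex-3-en-1-one (C2 epimers) | CC1C=C[C@H](CC1=O)C(C)C
F4 | step 2 | (3S,4R,5R)-3,4-epoxy-2-methyl-5-(propan-2-yl)cyclohexan-1-one (epoxide trans to isopropyl, C2 epimers) | CC1[C@@H]2O[C@@H]2[C@H](CC1=O)C(C)C
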